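**Plan**

- Numbering: tetronic acid O1, C2(=O), C3(Me), C4(OH), C5; side chain C6 to C18, with the 3-furyl group on C18.
- West cuts: C3–C4 (Dieckmann) and the O1–C2 acyl bond (propanoate), then C9–C10 (alkenyl–alkenyl coupling), then C8=C9 (iodo-olefination of a C8 aldehyde). The C8 aldehyde and the C5 hydroxyl fold back into the oxolane O1–C5–C6–C7–C8 carrying the C4 ester, which is the tetrahydro form of methyl 4-methylfuran-2-carboxylate.
- East cuts: C11–CH3 with C10–metal (carboalumination of a C10≡C11 alkyne), C11–C12 (acetylide alkylation), C18–furan (B-alkyl Suzuki), C17=C18 (Wittig), back to (R)-citronellal.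
- Forward: the furan is saturated (no ring is closed), oxidised at C8 to the lactone, half-reduced and opened; the east alkyne is joined at C9–C10; the tetronic acid ring closes last.
- Stereochemistry: C5 and C7 are set together by the cis hydrogenation, with the catalyst choosing the face. C15 comes from (R)-citronellal, 8E from the Takai reaction and 10E from syn-carboalumination.

Key step: step 2

Remark (assumption): the antipode of the carbene ligand (and of the prolinate in the first fallback) that leads to the (2R,4R) series is fixed in a pilot run; the route is the same for either. The target is drawn as its 4-hydroxyfuran-2(5H)-one tautomer.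

**Route**

Step 1
Reactants: 1 methyl 4-bromofuran-2-carboxylate; 2 methylboronic acid
Product: 3 methyl 4-methylfuran-2-carboxylate
Conditions: Pd(PPh3)4 (5 mol %), K2CO3, 1,4-dioxane, 100 °C
Reagents that add atoms: none
Why: Suzuki–Miyaura methylation, in which zerovalent palladium inserts into the C–Br bond of the electron-poor furan and the methyl group is transferred from the carbonate-activated boronic acid, a standard coupling for heteroaryl bromides that leaves the ester alone.

Step 2
Reactants: 3 methyl 4-methylfuran-2-carboxylate
Product: 5 methyl (2R,4R)-4-methyloxolane-2-carboxylate, via dihydrofuroate 4 (not isolated)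
Conditions: Ru(cod)(2-methylallyl)2 (5 mol %), C2-symmetric 1,3-bis[1-(naphthalen-1-yl)ethyl]-4,5-dihydroimidazolium tetrafluoroborate (10 mol %; ligand antipode chosen for the 2R,4R ester), KOtBu (15 mol %), n-hexane, 70 °C (catalyst formation); then 3, H2 (60 bar), 25 °C
Reagents that add atoms: none
Why: The ruthenium–carbene hydride binds one face of the flat furan and transfers H2 syn, first across the less substituted C4=C5 enol-ether bond to give the dihydrofuroate 4 and then across the remaining 2-alkoxyacrylate C2=C3 bond, so only four C–H bonds form and no ring is closed. The closest known reaction type is the enantioselective hydrogenation of 2,4- and 2,5-disubstituted furans and of benzofurans with Ru(cod)(2-methylallyl)2 and chiral N-heterocyclic carbenes, together with the auxiliary-directed hydrogenation of 2-furoic amides. Ring C4 (C7 of the target) is fixed in the first, catalyst-controlled addition, the chiral pocket of the naphthylethyl carbene choosing the furan face. Ring C2 (C5 of the target) follows in the second addition, which should come from the same face because the metal stays on it and because that face is also the one opposite the new methyl group, so ester and methyl end up cis. The step needs face selectivity, cis selectivity and chemoselectivity for the ring over the ester; the 2,4-pattern offers the catalyst two clearly different ring edges (small methyl against coordinating ester next to oxygen), and an ester is not reduced by this catalyst at 25 °C. Full saturation is expected under pressure because the non-aromatic intermediate 4 is more easily reduced than the furan itself.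

Step 3
Reactants: 5 methyl (2R,4R)-4-methyloxolane-2-carboxylate
Product: 6 methyl (2R,4R)-4-methyl-5-oxooxolane-2-carboxylate
Conditions: RuCl3·xH2O (5 mol %), NaIO4 (3 equiv), EtOAc/MeCN/H2O, rt
Reagents that add atoms: sodium periodate, [Na+].[O-]I(=O)(=O)=O (oxygen delivered through RuO4); water, O
Why: Ruthenium tetroxide, made in the flask from RuCl3 and periodate, oxidises an ether α-CH2 to the lactone carbonyl (the oxygen counterpart of the prolinate-to-pyroglutamate oxidation); the C2–H next to oxygen is deactivated by the ester, so only C5 should react, and neither stereocentre is involved under these neutral conditions.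

Step 4
Reactants: 6 methyl (2R,4R)-4-methyl-5-oxooxolane-2-carboxylate
Product: 7 methyl (2R,4R)-5-hydroxy-4-methyloxolane-2-carboxylate (both anomers)
Conditions: disiamylborane (3 equiv, from BH3·THF and 2-methylbut-2-ene, THF, 0 °C), THF, 0 °C to rt; then H2O
Reagents that add atoms: none
Why: Chemoselective lactone-to-lactol reduction with an electrophilic dialkylborane, which reduces γ-lactones and stops at the stable O-boryl hemiacetal while open-chain esters are essentially inert to it (the selectivity used for acylated aldonolactones), so the methyl ester and the C4 centre next to the masked aldehyde should survive.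

Step 5
Reactants: 7 methyl (2R,4R)-5-hydroxy-4-methyloxolane-2-carboxylate
Product: 8 methyl (2R,4R,5E)-2-hydroxy-6-iodo-4-methylhex-5-enoate
Conditions: CrCl2 (8 equiv), CHI3 (3 equiv), 1,4-dioxane/THF 6:1, 0 °C to rt
Reagents that add atoms: iodoform, IC(I)I
Why: Takai iodo-olefination, in which the lactol is in equilibrium with its hydroxy aldehyde and this is trapped by the geminal dichromium species formed from CHI3 and divalent chromium to give the (E)-iodoalkene; the mild, non-basic medium should keep the α-methyl centre intact and leaves the hydroxy ester untouched.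

Step 6
Reactants: 8 methyl (2R,4R,5E)-2-hydroxy-6-iodo-4-methylhex-5-enoate
Product: 9 methyl (2R,4R,5E)-6-iodo-4-methyl-2-(propanoyloxy)hex-5-enoate
Conditions: (EtCO)2O, Et3N, DMAP (cat.), CH2Cl2, 0 °C
Reagents that add atoms: propanoic anhydride, CCC(=O)OC(=O)CC
Why: DMAP-catalysed O-acylation of the secondary α-hydroxy ester, with no event at either stereocentre.

Step 7
Reactants: 10 (R)-citronellal
Product: 11 (4R)-4,8-dimethylnona-1,7-diene
Conditions: MePPh3Br, KOtBu, THF, 0 °C to rt
Reagents that add atoms: methyltriphenylphosphonium bromide, C[P+](c1ccccc1)(c1ccccc1)c1ccccc1.[Br-]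
Why: Wittig methylenation of the aldehyde with the unstabilised ylide; the stereocentre is β to the carbonyl and is not at risk.

Step 8
Reactants: 11 (4R)-4,8-dimethylnona-1,7-diene; 12 3-bromofuran
Product: 14 3-[(4S)-4,8-dimethylnon-7-en-1-yl]furan, via B-alkyl-9-BBN adduct 13 (not isolated)
Conditions: 9-BBN, THF, 0 °C to rt; then 12, Pd(dppf)Cl2 (3 mol %), 3 M aq. NaOH, THF, 65 °C
Reagents that add atoms: none
Why: 9-BBN hydroborates the monosubstituted alkene at its terminus and ignores the trisubstituted one, and the B-alkyl Suzuki–Miyaura coupling then joins the primary alkylborane to C3 of the bromofuran under hydroxide activation (the descriptor changes from R to S by priority only).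

Step 9
Reactants: 14 3-[(4S)-4,8-dimethylnon-7-en-1-yl]furan
Product: 16 (4S)-7-(furan-3-yl)-4-methylheptanal, via vicinal diol 15 (not isolated)
Conditions: OsO4 (2 mol %), NaIO4 (4 equiv), 2,6-lutidine (2 equiv), 1,4-dioxane/H2O 3:1, rt
Reagents that add atoms: osmium tetroxide, O=[Os](=O)(=O)=O; sodium periodate, [Na+].[O-]I(=O)(=O)=O
Why: Lemieux–Johnson cleavage, in which catalytic OsO4 dihydroxylates the electron-rich trisubstituted alkene much faster than the aromatic furan and periodate cleaves the diol and returns the osmium to its active oxide, 2,6-lutidine holding back over-oxidation.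

Step 10
Reactants: 16 (4S)-7-(furan-3-yl)-4-methylheptanal
Product: 17 (4S)-7-(furan-3-yl)-4-methylheptan-1-ol
Conditions: NaBH4, MeOH, 0 °C
Reagents that add atoms: none
Why: Borohydride reduction of the aldehyde to the primary alcohol.

Step 11
Reactants: 17 (4S)-7-(furan-3-yl)-4-methylheptan-1-ol
Product: 18 (4S)-7-(furan-3-yl)-4-methylheptyl 4-methylbenzenesulfonate
Conditions: TsCl, pyridine, CH2Cl2, 0 °C to rt
Reagents that add atoms: 4-methylbenzenesulfonyl chloride, Cc1ccc(cc1)S(Cl)(=O)=O
Why: Sulfonylation of the primary alcohol under basic conditions, which keeps acid and electrophilic halogen away from the furan.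

Step 12
Reactants: 18 (4S)-7-(furan-3-yl)-4-methylheptyl 4-methylbenzenesulfonate
Product: 19 3-[(4R)-4-methylnon-8-yn-1-yl]furan
Conditions: LiC≡CH·H2NCH2CH2NH2 (lithium acetylide–ethylenediamine), DMSO, 10 °C to rt
Reagents that add atoms: lithium acetylide–ethylenediamine complex, [Li+].[C-]#C.NCCN
Why: SN2 alkylation of lithium acetylide by the primary tosylate in DMSO, the standard entry to terminal alkynes, far from the stereocentre (the descriptor returns to R by priority only).

Step 13
Reactants: 19 3-[(4R)-4-methylnon-8-yn-1-yl]furan; 9 methyl (2R,4R,5E)-6-iodo-4-methyl-2-(propanoyloxy)hex-5-enoate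
Product: 22 methyl (2R,4R,5E,7E,12R)-15-(furan-3-yl)-4,8,12-trimethyl-2-(propanoyloxy)pentadeca-5,7-dienoate, via alkenyldimethylalane 20 (not isolated), via alkenylzinc chloride 21 (not isolated)
Conditions: 19, AlMe3 (2.5 equiv), Cp2ZrCl2 (0.25 equiv), CH2Cl2, 0 °C to rt; volatiles removed in vacuo; ZnCl2, THF, 0 °C; then 9, Pd(PPh3)4 (5 mol %), THF, rt
Reagents that add atoms: trimethylaluminium, C[Al](C)C
Why: Negishi sequence, in which zirconium-catalysed syn-methylalumination puts CH3 on C11 and aluminium on C10 (hence 10E), transmetalation to zinc and coupling at zerovalent palladium with the (E)-iodoalkene go with retention at both carbons, and alkenylzinc reagents are known to spare esters (couplings with β-haloacrylates) once the excess AlMe3 has been pumped off.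

Step 14
Reactants: 22 methyl (2R,4R,5E,7E,12R)-15-(furan-3-yl)-4,8,12-trimethyl-2-(propanoyloxy)pentadeca-5,7-dienoate
Product: 23 (5R)-5-[(2R,3E,5E,10R)-13-(furan-3-yl)-2,6,10-trimethyltrideca-3,5-dien-1-yl]-4-hydroxy-3-methylfuran-2(5H)-one
Conditions: LiN(SiMe3)2 (2.5 equiv), THF, −78 to 0 °C; then 1 M HCl
Reagents that add atoms: none
Why: Dieckmann cyclisation, in which kinetic deprotonation of the unhindered propanoyl CH2 at −78 °C is followed by attack of that enolate on the neighbouring methyl ester with loss of methoxide to give the 3-methyltetronate, the second equivalent of base being taken up by this acidic product, whose anion protects C5 from deprotonation until the acidic work-up.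

**Compound list**

1 | methyl 4-bromofuran-2-carboxylate | COC(=O)c1cc(Br)co1 | starting material
2 | methylboronic acid | CB(O)O | starting material
3 | methyl 4-methylfuran-2-carboxylate | COC(=O)c1cc(C)co1 | intermediate
4 | methyl (4R)-4-methyl-4,5-dihydrofuran-2-carboxylate | COC(=O)C1=C[C@@H](C)CO1 | intermediate (not isolated)
5 | methyl (2R,4R)-4-methyloxolane-2-carboxylate | COC(=O)[C@H]1C[C@@H](C)CO1 | intermediate
6 | methyl (2R,4R)-4-methyl-5-oxooxolane-2-carboxylate | COC(=O)[C@H]1C[C@@H](C)C(=O)O1 | intermediate
7 | methyl (2R,4R)-5-hydroxy-4-methyloxolane-2-carboxylate (both anomers) | COC(=O)[C@H]1C[C@@H](C)C(O)O1 | intermediate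
8 | methyl (2R,4R,5E)-2-hydroxy-6-iodo-4-methylhex-5-enoate | COC(=O)[C@H](O)C[C@@H](C)/C=C/I | intermediate
9 | methyl (2R,4R,5E)-6-iodo-4-methyl-2-(propanoyloxy)hex-5-enoate | COC(=O)[C@H](OC(=O)CC)C[C@@H](C)/C=C/I | intermediate
10 | (R)-citronellal, (3R)-3,7-dimethyloct-6-enal | CC(C)=CCC[C@@H](C)CC=O | starting material
11 | (4R)-4,8-dimethylnona-1,7-diene | CC(C)=CCC[C@@H](C)CC=C | intermediate
12 | 3-bromofuran | Brc1ccoc1 | starting material
13 | 9-[(4S)-4,8-dimethylnon-7-en-1-yl]-9-borabicyclo[3.3.1]nonane | CC(C)=CCC[C@@H](C)CCCB1C2CCCC1CCC2 | intermediate (not isolated)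
14 | 3-[(4S)-4,8-dimethylnon-7-en-1-yl]furan | CC(C)=CCC[C@@H](C)CCCc1ccoc1 | intermediate
15 | (6S)-9-(furan-3-yl)-2,6-dimethylnonane-2,3-diol (both C3 epimers) | CC(C)(O)C(O)CC[C@@H](C)CCCc1ccoc1 | intermediate (not isolated)
16 | (4S)-7-(furan-3-yl)-4-methylheptanal | O=CCC[C@@H](C)CCCc1ccoc1 | intermediate
17 | (4S)-7-(furan-3-yl)-4-methylheptan-1-ol | OCCC[C@@H](C)CCCc1ccoc1 | intermediate
18 | (4S)-7-(furan-3-yl)-4-methylheptyl 4-methylbenzenesulfonate | Cc1ccc(cc1)S(=O)(=O)OCCC[C@@H](C)CCCc1ccoc1 | intermediate
19 | 3-[(4R)-4-methylnon-8-yn-1-yl]furan | C#CCCC[C@@H](C)CCCc1ccoc1 | intermediate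
20 | [(1E,6S)-9-(furan-3-yl)-2,6-dimethylnon-1-en-1-yl]dimethylalane | C[Al](C)/C=C(\C)CCC[C@@H](C)CCCc1ccoc1 | intermediate (not isolated)
21 | chloro[(1E,6S)-9-(furan-3-yl)-2,6-dimethylnon-1-en-1-yl]zinc | Cl[Zn]/C=C(\C)CCC[C@@H](C)CCCc1ccoc1 | intermediate (not isolated)
22 | methyl (2R,4R,5E,7E,12R)-15-(furan-3-yl)-4,8,12-trimethyl-2-(propanoyloxy)pentadeca-5,7-dienoate | COC(=O)[C@H](OC(=O)CC)C[C@@H](C)/C=C/C=C(\C)CCC[C@@H](C)CCCc1ccoc1 | intermediate
23 | (5R)-5-[(2R,3E,5E,10R)-13-(furan-3-yl)-2,6,10-trimethyltrideca-3,5-dien-1-yl]-4-hydroxy-3-methylfuran-2(5H)-one | CC1=C(O)[C@@H](C[C@@H](C)/C=C/C=C(\C)CCC[C@@H](C)CCCc2ccoc2)OC1=O | target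

**Count**

Total steps: 14. Longest linear sequence: 8 steps (steps 1 to 6, 13 and 14 from compound 1; equally steps 7 to 14 from compound 10).

**Steps most likely to fail**

1. Step 2. What may go wrong: the catalyst may discriminate the two faces of an ester-bearing furan poorly, or the reduction may stall at the half-hydrogenated stage. The fallback moves the stereocontrol from the catalyst to a covalently bound auxiliary; it sets out from 3 and comes back at 5.
   - Saponification of 3 (LiOH, THF/H2O) should give 4-methylfuran-2-carboxylic acid F1.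
   - Coupling with methyl prolinate (EDC·HCl, HOBt, iPr2NEt, CH2Cl2), using the enantiomer that leads to 5, gives methyl 1-(4-methylfuran-2-carbonyl)pyrrolidine-2-carboxylate F2.
   - Hydrogenation over Rh/Al2O3 (H2, MeOH, rt), with the prolinate shielding one face of the adsorbed furan, should give methyl 1-[(2R,4R)-4-methyloxolane-2-carbonyl]pyrrolidine-2-carboxylate F3, to be freed of minor diastereomers by chromatography.
   - Hydrolysis (6 M HCl, reflux) releases (2R,4R)-4-methyloxolane-2-carboxylic acid F4, and Fischer esterification (MeOH, cat. H2SO4) returns 5.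
   - The prolinate antipode that gives the required facial sense is assigned by the pilot run.

2. Step 4. What may go wrong: loss of chemoselectivity, with hydride delivered to the activated 2-alkoxy ester, or incomplete conversion of the lactone. The fallback carries the carboxyl group as a tert-butyl ester that iBu2AlH leaves alone; it sets out from 5 and comes back at 8.
   - Saponification of 5 (LiOH, THF/H2O) gives the acid F4 already described.
   - tert-Butyl 2,2,2-trichloroacetimidate with catalytic BF3·OEt2 converts it into tert-butyl (2R,4R)-4-methyloxolane-2-carboxylate F5.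
   - RuCl3/NaIO4 as in step 3 gives tert-butyl (2R,4R)-4-methyl-5-oxooxolane-2-carboxylate F6.
   - iBu2AlH (1.1 equiv, CH2Cl2, −78 °C) reduces only the lactone, to tert-butyl (2R,4R)-5-hydroxy-4-methyloxolane-2-carboxylate F7.
   - CrCl2/CHI3 as in step 5 gives tert-butyl (2R,4R,5E)-2-hydroxy-6-iodo-4-methylhex-5-enoate F8.
   - HCl in methanol (rt to 40 °C) exchanges the tert-butyl for the methyl ester and delivers 8.

3. Step 13. What may go wrong: methyl transfer or Lewis-acid attack by residual methylaluminium species on the two ester groups, or sluggish transmetalation with homocoupling of the iodide. The fallback replaces the aluminium/zinc coupling by a neutral Stille coupling; it sets out from 19 and comes back at 22.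
   - Carboalumination of 19 as in step 13, followed by I2 in THF at −30 °C, gives 3-[(4S,8E)-9-iodo-4,8-dimethylnon-8-en-1-yl]furan F9.
   - Iodine–lithium exchange (t-BuLi, Et2O, −78 °C) and quenching with Bu3SnCl gives tributyl[(1E,6S)-9-(furan-3-yl)-2,6-dimethylnon-1-en-1-yl]stannane F10.
   - Coupling of F10 with 9 (Pd2(dba)3, AsPh3, CuI, NMP, rt) should deliver 22 with both alkene geometries retained and the esters untouched.

**Further compounds**

F1 | step 2 | 4-methylfuran-2-carboxylic acid | Cc1coc(C(=O)O)c1
F2 | step 2 | methyl 1-(4-methylfuran-2-carbonyl)pyrrolidine-2-carboxylate (the structures of F2 and F3 do not show the hand of the prolinate) | COC(=O)C1CCCN1C(=O)c1cc(C)co1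
F3 | step 2 | methyl 1-[(2R,4R)-4-methyloxolane-2-carbonyl]pyrrolidine-2-carboxylate | COC(=O)C1CCCN1C(=O)[C@H]1C[C@@H](C)CO1
F4 | step 2 | (2R,4R)-4-methyloxolane-2-carboxylic acid | OC(=O)[C@H]1C[C@@H](C)CO1
F5 | step 4 | tert-butyl (2R,4R)-4-methyloxolane-2-carboxylate | CC(C)(C)OC(=O)[C@H]1C[C@@H](C)CO1
F6 | step 4 | tert-butyl (2R,4R)-4-methyl-5-oxooxolane-2-carboxylate | CC(C)(C)OC(=O)[C@H]1C[C@@H](C)C(=O)O1
F7 | step 4 | tert-butyl (2R,4R)-5-hydroxy-4-methyloxolane-2-carboxylate (both anomers) | CC(C)(C)OC(=O)[C@H]1C[C@@H](C)C(O)O1
F8 | step 4 | tert-butyl (2R,4R,5E)-2-hydroxy-6-iodo-4-methylhex-5-enoate | CC(C)(C)OC(=O)[C@H](O)C[C@@H](C)/C=C/I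
F9 | step 13 | 3-[(4S,8E)-9-iodo-4,8-dimethylnon-8-en-1-yl]furan | I/C=C(\C)CCC[C@@H](C)CCCc1ccoc1
F10 | step 13 | tributyl[(1E,6S)-9-(furan-3-yl)-2,6-dimethylnon-1-en-1-yl]stannane | CCCC[Sn](CCCC)(CCCC)/C=C(\C)CCC[C@@H](C)CCCc1ccoc1
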